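**Retrosynthetic overview**
1. Ring C: the O1–C2 bond of the (2S)-flavanone goes back to the open, unprotected 2'-hydroxychalcone. In the forward direction an enzyme-controlled oxa-Michael closure sets C2.
2. The chalcone Cα=Cβ bond goes back to 3-prenylresacetophenone and 2,2-dimethylchroman-6-carbaldehyde (Claisen–Schmidt condensation without protecting groups).
3. The dimethylpyran ring (ring D) goes back to an ortho-prenylphenol, made in the same pot from 4-hydroxybenzaldehyde and isoprene by prenyl cation chemistry.
4. The ring A prenyl group goes back to 2,4-dihydroxyacetophenone and prenyl bromide (phenoxide C-alkylation).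
5. Ring order: ring D first, under acid, before the acid-sensitive ring A prenylphenol exists. Ring C last, near neutral pH, so that C2 never meets strong acid or base.

Assumption: the centre written [C@H] in the given SMILES is C2 with S configuration (natural flavanone series), and the enzyme of step 4 counts as a catalyst obtained by routine E. coli expression of a synthetic gene, not as a starting material.

Step 1
Reactants: 1 2,4-dihydroxyacetophenone; 2 prenyl bromide (1-bromo-3-methylbut-2-ene)
Product: 3 1-[2,4-dihydroxy-3-(3-methylbut-2-en-1-yl)phenyl]ethanone
Conditions: KOH (2.2 equiv), H2O, 0 °C; 2 (1.0 equiv) dropwise, 0 °C → rt, 16 h; dilute HCl; SiO2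
Reagents that add atoms: none
Why: Phenoxide C-alkylation (the laboratory counterpart of aromatic prenyl transfer): in water the phenoxide oxygens are tied up by hydrogen bonding, so the soft allylic bromide is taken by carbon in an SN2 reaction, mainly at C3, which lies ortho to both oxygens and is the most electron-rich site of the resorcinol dianion; the 5-prenyl isomer and the 4-O-prenyl ether are removed on SiO2, and no stereocentre is formed.

Step 2
Reactants: 4 4-hydroxybenzaldehyde; 5 isoprene
Product: 7 2,2-dimethylchroman-6-carbaldehyde, via 4-hydroxy-3-prenylbenzaldehyde 6 (not isolated)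
Conditions: 85% H3PO4, xylene, 5 (1.5 equiv, slow addition), 30–35 °C, 24 h
Reagents that add atoms: none
Why: Friedel–Crafts prenylation followed by Markovnikov intramolecular hydroalkoxylation (ortho-prenylphenol to chroman, as in the plant): H3PO4 turns isoprene into the dimethylallyl cation, which attacks the only activated position of 4 (ortho to OH, meta to CHO) to give 6, and protonation of its trisubstituted alkene gives a tertiary cation that the neighbouring phenol traps in a 6-endo closure; no stereocentre is formed.

Step 3
Reactants: 3 1-[2,4-dihydroxy-3-(3-methylbut-2-en-1-yl)phenyl]ethanone; 7 2,2-dimethylchroman-6-carbaldehyde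
Product: 9 (E)-1-[2,4-dihydroxy-3-(3-methylbut-2-en-1-yl)phenyl]-3-(2,2-dimethylchroman-6-yl)prop-2-en-1-one, via aldol adduct 8 (not isolated)
Conditions: KOH (50% aq., 10 equiv), EtOH, N2, rt, 48 h; cold dilute HCl to pH 4
Reagents that add atoms: none
Why: Claisen–Schmidt condensation: aldehyde 7 cannot enolise and has no acidic OH to deactivate it, the two phenols of 3 are masked in the flask as phenoxides, E1cB loss of water from racemic 8 erases its carbinol centre and gives the conjugated E-enone, and strong base holds the product in the open chalcone form until the cold quench, while the prenyl and chroman groups are inert to KOH.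

Step 4
Reactants: 9 (E)-1-[2,4-dihydroxy-3-(3-methylbut-2-en-1-yl)phenyl]-3-(2,2-dimethylchroman-6-yl)prop-2-en-1-one
Product: 10 euchrenone a17 = (2S)-2-(2,2-dimethylchroman-6-yl)-7-hydroxy-8-(3-methylbut-2-en-1-yl)chroman-4-one
Conditions: recombinant Medicago sativa chalcone isomerase (type 2 CHI, 0.5 mol%), 50 mM KH2PO4/K2HPO4 pH 7.5, 5% v/v DMSO, 2-hydroxypropyl-β-cyclodextrin, 9 fed to 0.5 mM, 25 °C, dark, N2; EtOAc extraction at pH 6
Reagents that add atoms: none
Why: Proposed new method: chalcone isomerase-catalysed 6-endo-trig intramolecular oxa-Michael addition on a non-native substrate, the closest known reaction being the closure of isoliquiritigenin (same 2',4'-dihydroxy, 6'-deoxy ring A) to (2S)-liquiritigenin by this legume enzyme; the largely apolar cleft fixes the enone, a hydrogen-bond network (Thr48, Tyr106 and a bound water) polarises the carbonyl, and the 2'-oxyanion can reach only the Si face of Cβ, which sets C2 as S, and since the chelated 6'-deoxychalcone closes only very slowly by itself at pH 7.5 while the native acceleration is about 10^7, even a 10^3 to 10^4-fold loss of rate still outruns the racemic background, with the centre safe afterwards because this is the last step and the work-up is mildly acidic.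

**Compound list**
1 | 2,4-dihydroxyacetophenone | CC(=O)c1ccc(O)cc1O | starting material
2 | prenyl bromide (1-bromo-3-methylbut-2-ene) | CC(C)=CCBr | starting material
3 | 1-[2,4-dihydroxy-3-(3-methylbut-2-en-1-yl)phenyl]ethanone | CC(=O)c1ccc(O)c(CC=C(C)C)c1O | intermediate
4 | 4-hydroxybenzaldehyde | O=Cc1ccc(O)cc1 | starting material
5 | isoprene | C=CC(C)=C | starting material
6 | 4-hydroxy-3-(3-methylbut-2-en-1-yl)benzaldehyde (not isolated) | CC(C)=CCc1cc(C=O)ccc1O | intermediate
7 | 2,2-dimethylchroman-6-carbaldehyde | CC1(C)CCc2cc(C=O)ccc2O1 | intermediate
8 | 1-[2,4-dihydroxy-3-(3-methylbut-2-en-1-yl)phenyl]-3-(2,2-dimethylchroman-6-yl)-3-hydroxypropan-1-one (racemic aldol adduct; not isolated) | CC(C)=CCc1c(O)ccc(C(=O)CC(O)c2ccc3c(c2)CCC(C)(C)O3)c1O | intermediate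
9 | (E)-1-[2,4-dihydroxy-3-(3-methylbut-2-en-1-yl)phenyl]-3-(2,2-dimethylchroman-6-yl)prop-2-en-1-one | CC(C)=CCc1c(O)ccc(C(=O)/C=C/c2ccc3c(c2)CCC(C)(C)O3)c1O | intermediate
10 | euchrenone a17, (2S)-2-(2,2-dimethylchroman-6-yl)-7-hydroxy-8-(3-methylbut-2-en-1-yl)chroman-4-one | CC(C)=CCc1c(O)ccc2c1O[C@H](c1ccc3c(c1)CCC(C)(C)O3)CC2=O | target

**Step count:** 4 steps in total, with steps 1 and 2 run in parallel.

**Longest linear sequence:** 3 steps (1 → 3 → 9 → 10, or 4 → 7 → 9 → 10).

**Steps most likely to fail**

The ring C closure (step 4) is the most exposed step.
- **Risk:** the wild-type cleft may refuse the 3'-prenyl group or the fused pyran ring, and 9 is barely soluble in buffer. Success is judged by chiral HPLC and by the circular dichroism signature of the 2S series.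
- **Fallback:** give up catalyst control and resolve instead. Setting out from 9, NaOAc in refluxing EtOH closes ring C without facial control to the racemic flavanone F1.
- Preparative chiral SFC on an amylose tris(3,5-dimethylphenylcarbamate) phase then gives 10 and the (2R)-flavanone F2.
- F2 goes back into the NaOAc/EtOH reflux. Reversible ring opening through 9 racemises it to F1 for another pass, so no material is lost.
- This fallback comes back to the route at 10.

The ring A prenylation (step 1) is the second risk.
- **Risk:** C3 competes with C5, with O-alkylation and with double alkylation, so 30–40% is the realistic yield and the separation may be tedious.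
- **Fallback:** replace intermolecular C-alkylation by intramolecular [3,3] delivery. Setting out from 1, 3-chloro-3-methylbut-1-yne, K2CO3, KI and catalytic CuI in acetone at 55 °C etherify only the free, non-chelated 4-OH to the dimethylpropargyl ether F3.
- H2 over Pd/CaCO3 poisoned with Pb(OAc)2 and quinoline stops at the 1,1-dimethylallyl ether F4.
- Heating F4 in N,N-diethylaniline at 130 °C triggers the aromatic Claisen rearrangement. For chelated resacetophenone ethers this goes to C3 and inverts the allyl unit into the prenyl group.
- This fallback comes back to the route at 3.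

The one-pot annulation (step 2) is the third risk.
- **Risk:** the formyl group deactivates the ring, isoprene oligomerises in acid, and a second alkylation at C8 of the chroman is possible.
- **Fallback:** split the cationic annulation into an anionic C–C bond formation and a separate ring closure. Setting out from 4, aqueous KOH and 2 (conditions of step 1) give the ortho-C-prenylated phenol 6, now isolated on SiO2 from the O-prenyl ether.
- The sulfonic acid resin Amberlyst 15 (H+ form) in toluene at 80 °C then closes the pyran ring by the same Markovnikov hydroalkoxylation.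
- This fallback comes back to the route at 7. Compounds outside the list: none F0.

**Further compounds**
F1 | step 4 | racemic 2-(2,2-dimethylchroman-6-yl)-7-hydroxy-8-(3-methylbut-2-en-1-yl)chroman-4-one | CC(C)=CCc1c(O)ccc2c1OC(c1ccc3c(c1)CCC(C)(C)O3)CC2=O
F2 | step 4 | (2R)-2-(2,2-dimethylchroman-6-yl)-7-hydroxy-8-(3-methylbut-2-en-1-yl)chroman-4-one | CC(C)=CCc1c(O)ccc2c1O[C@@H](c1ccc3c(c1)CCC(C)(C)O3)CC2=O
F3 | step 1 | 1-[2-hydroxy-4-(2-methylbut-3-yn-2-yloxy)phenyl]ethanone | CC(=O)c1ccc(OC(C)(C)C#C)cc1O
F4 | step 1 | 1-[2-hydroxy-4-(2-methylbut-3-en-2-yloxy)phenyl]ethanone | CC(=O)c1ccc(OC(C)(C)C=C)cc1O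
F0 | step 2 | none | none
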